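The pitfall with these two runs, which differ in free catalyst, was to read the order from the slopes near the level asked about. The late stretches gave 3.26, but the red slope rested on a gain of 4 percentage points against a scatter of 1.5 points per reading.

| setting | grey | red | flask |
|---|---|---|---|
| substrate | 27 mM | 27 mM | 27 mM |
| partner | 135 mM | 135 mM | 135 mM |
| free catalyst | 18 µM | 12 µM | 18 µM |
| remark | the very flask that is asked about, followed so far | run made earlier |  |

| grey: time / h | grey: product / % | red: time / h | red: product / % |
|---|---|---|---|
| 0.667 | 7 | 2.50 | 7 |
| 1.33 | 5 | 5.00 | 14 |
| 3.00 | 13 | 8.00 | 15 |
| 8.00 | 28 | 10.0 | 18 |

(each reading ± 1.5 percentage points)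

1. apparent order in free catalyst when 20% of the substrate are converted (percent change of the rate of making product for one percent more free catalyst charged)



So I ranked the stretches by emptying time, the time the whole substrate would need at that stretch's pace. The grey start gave 23.1 h, the later grey stretch 33.3 h, the red start 35.7 h and the later red stretch 125 h, each time longer than the one before. Both runs were therefore slowing. At the early end, where the two starts had made similar product, the emptying times gave an order of 1.08.

To join that end to the noisy late one, I compared both runs at 8.00 h. The readings 28% and 15% gave 1.54, give or take 0.280, for the equal-time order, the logarithm of the product ratio over the logarithm of the charge ratio. The forecast stood lower at 1.4, reasoning that “the faster run reaches 20 % with more catalyst surviving”.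

The flask gave 1.3, reached at 5.50 h.

    partner + free catalyst → catalyst intermediate A (k = 840 L mol⁻¹ h⁻¹)
    substrate + catalyst intermediate A → catalyst intermediate B (k = 23000 L mol⁻¹ h⁻¹)
    catalyst intermediate B → free catalyst + product (k = 27000 h⁻¹)
    free catalyst ⇌ dormant form (K = 1.80, k = 0.390 h⁻¹)

The forecast held. My equal-time order of 1.54 compared product from two scattered readings at unequal conversions, not rates at one conversion, so its gap of 0.240 from the flask's value confirmed nothing. The conversion of free catalyst into dormant form, both ways, raised the order above first: with that step taken away, the order at the same conversion fell from 1.3 to 1.0.

Readings and results are calculated with constants of no real substance, noise included.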